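**Retrosynthetic overview**

1. With C1 as the ester carbon, C2 next, C3–C6 the dioxane carbons and C7 onward the side chain, target 19 is cut at the C8–C9 bond. This gives the iodoethyl-1,2-dioxane 13 and the (E)-alkenyl iodide 18, which are joined last by a nickel-electrocatalytic cross-electrophile coupling.
2. Enabling feature: the saturated C7–C8 spacer between the quaternary ring carbon C6 of the 1,2-dioxane and the E-trisubstituted C9=C10 alkene. A C8 radical is γ to the ring oxygen on C6, so it is insulated from the O–O bond and from C2, C3 and C6, and the alkene geometry can be stored in 18.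
3. Ring order: a temporary oxetane is closed in step 3 and opened by H2O2 at C6 with inversion in step 7. The 1,2-dioxane, the only ring of the target, is then closed in step 8 by invertive 6-exo-tet displacement of a C3 mesylate.
4. (R)-Linalool supplies C3–C8 and the C6 methyl: its carbinol carbon is C6, its vinyl group is C7–C8 and its homoprenyl arm is C5–C4–C3. An anti-crotylboration adds C2, its methyl group and a vinyl group that serves as masked C1.
5. Iodide 18 comes from geranyl bromide by propargylation and zirconium-catalysed carboalumination–iodination.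

Key step: step 15

Assumption: commercial (R)-(−)-linalool is taken as enantiomerically pure. Any (S)-enantiomer would become a diastereomer after step 5 and should be removable by chromatography at the cyclic stage 9.

**Route**

Step 1
Reactants: 1 (R)-(−)-linalool
Product: 2 (3R)-3,7-dimethyloct-6-ene-1,3-diol
Conditions: 9-BBN, THF, 0 °C to rt; then NaOH, H2O2, 0 °C
Reagents that add atoms: hydrogen peroxide, OO
Why: Anti-Markovnikov hydroboration–oxidation in which the bulky 9-BBN adds to the monosubstituted vinyl group much faster than to the trisubstituted alkene, while the C–O bond of the carbinol stereocentre (future C6) is never broken.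

Step 2
Reactants: 2 (3R)-3,7-dimethyloct-6-ene-1,3-diol
Product: 3 (3R)-3-hydroxy-3,7-dimethyloct-6-en-1-yl 4-methylbenzenesulfonate
Conditions: TsCl, Et3N, DMAP (cat.), CH2Cl2, 0 °C
Reagents that add atoms: 4-methylbenzenesulfonyl chloride, Cc1ccc(cc1)S(=O)(=O)Cl
Why: Chemoselective sulfonylation, since the primary hydroxyl is tosylated readily and the tertiary hydroxyl is too hindered to react at 0 °C.

Step 3
Reactants: 3 (3R)-3-hydroxy-3,7-dimethyloct-6-en-1-yl 4-methylbenzenesulfonate
Product: 4 (2R)-2-methyl-2-(4-methylpent-3-en-1-yl)oxetane
Conditions: KOt-Bu, THF, 0 °C to rt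
Reagents that add atoms: none
Why: Intramolecular Williamson etherification (4-exo-tet) in which the tertiary alkoxide displaces the primary tosylate, so the configuration at the quaternary carbon is retained and the strained ring stores both the future peroxide site C6 and the C8 oxygen.

Step 4
Reactants: 4 (2R)-2-methyl-2-(4-methylpent-3-en-1-yl)oxetane
Product: 5 3-[(2R)-2-methyloxetan-2-yl]propanal
Conditions: O3, CH2Cl2, −78 °C; then Me2S, −78 °C to rt
Reagents that add atoms: ozone, [O-][O+]=O
Why: Ozonolysis with reductive work-up cleaves the only alkene to the C3 aldehyde, and the oxetane is inert to ozone and Me2S at low temperature.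

Step 5
Reactants: 5 3-[(2R)-2-methyloxetan-2-yl]propanal
Product: 6 (3S,4R)-3-methyl-6-[(2R)-2-methyloxetan-2-yl]hex-1-en-4-ol
Conditions: (E)-but-2-ene, n-BuLi, KOt-Bu, THF, −78 to −45 °C; (−)-Ipc2BOMe, −78 °C; BF3·OEt2 (1 equiv to borinate); then 5, −78 °C; NaOH, H2O2
Reagents that add atoms: (E)-but-2-ene, C/C=C/C
Why: Brown asymmetric crotylboration through a chair Zimmerman–Traxler transition state, in which the E geometry of the crotyl unit gives the anti C2/C3 relationship and the isopinocampheyl groups derived from (+)-α-pinene direct attack to the Si face of the aldehyde (4R carbinol), BF3·OEt2 being consumed by methoxide abstraction before the oxetane aldehyde is added.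

Step 6
Reactants: 6 (3S,4R)-3-methyl-6-[(2R)-2-methyloxetan-2-yl]hex-1-en-4-ol
Product: 7 (3S,4R)-3-methyl-6-[(2R)-2-methyloxetan-2-yl]hex-1-en-4-yl methanesulfonate
Conditions: MsCl, Et3N, CH2Cl2, 0 °C
Reagents that add atoms: methanesulfonyl chloride, CS(=O)(=O)Cl
Why: Mesylation forms an O–S bond only, so the carbinol configuration is kept, and the amine-buffered medium leaves the acid-sensitive oxetane closed.

Step 7
Reactants: 7 (3S,4R)-3-methyl-6-[(2R)-2-methyloxetan-2-yl]hex-1-en-4-yl methanesulfonate
Product: 8 (3S,4R,7S)-7-hydroperoxy-9-hydroxy-3,7-dimethylnon-1-en-4-yl methanesulfonate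
Conditions: H2O2 (anhydrous, excess), TMSOTf (cat.), Et2O, −78 to 0 °C
Reagents that add atoms: hydrogen peroxide, OO
Why: Lewis acid-mediated perhydrolysis of a 2,2-disubstituted oxetane, in which ring strain and the partial positive charge at the tertiary carbon direct H2O2 to C6 and backside attack on the activated, still bonded C–O unit gives the tertiary hydroperoxide with inversion, which sets C6, while mesylate and terminal alkene are inert.

Step 8
Reactants: 8 (3S,4R,7S)-7-hydroperoxy-9-hydroxy-3,7-dimethylnon-1-en-4-yl methanesulfonate
Product: 9 2-{(3S,6S)-6-[(2S)-but-3-en-2-yl]-3-methyl-1,2-dioxan-3-yl}ethan-1-ol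
Conditions: KOt-Bu (1 equiv), 18-crown-6 (cat.), THF, 0 °C
Reagents that add atoms: none
Why: Intramolecular alkylation of a hydroperoxide (6-exo-tet SN2), in which one equivalent of base deprotonates only the more acidic OOH group and the α-effect peroxy anion displaces the mesylate with inversion, which sets C3 and closes the 1,2-dioxane with the butenyl group and the hydroxyethyl arm trans.

Step 9
Reactants: 9 2-{(3S,6S)-6-[(2S)-but-3-en-2-yl]-3-methyl-1,2-dioxan-3-yl}ethan-1-ol
Product: 11 (2R)-2-[(3S,6S)-6-(2-hydroxyethyl)-6-methyl-1,2-dioxan-3-yl]propanoic acid, via aldehyde 10 (not isolated)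
Conditions: O3, CH2Cl2, −78 °C; Me2S; then NaClO2, NaH2PO4, 2-methylbut-2-ene, t-BuOH/H2O, 0 °C to rt
Reagents that add atoms: ozone, [O-][O+]=O; sodium chlorite, [Na+].[O-]Cl=O
Why: Ozonolysis of the only alkene followed by Pinnick oxidation of the crude aldehyde, both tolerated by a dialkyl peroxide and by the primary alcohol, and the absence of base and of chromatography at the aldehyde stage protects C2 from epimerisation and the ring from β-elimination.

Step 10
Reactants: 11 (2R)-2-[(3S,6S)-6-(2-hydroxyethyl)-6-methyl-1,2-dioxan-3-yl]propanoic acid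
Product: 12 methyl (2R)-2-[(3S,6S)-6-(2-hydroxyethyl)-6-methyl-1,2-dioxan-3-yl]propanoate
Conditions: TMSCHN2, toluene/MeOH, 0 °C
Reagents that add atoms: (trimethylsilyl)diazomethane, C[Si](C)(C)C=[N+]=[N-]
Why: Methyl esterification with TMS-diazomethane proceeds by protonation of the reagent by the acid alone, so the alcohol, the peroxide and the C2 stereocentre are untouched.

Step 11
Reactants: 12 methyl (2R)-2-[(3S,6S)-6-(2-hydroxyethyl)-6-methyl-1,2-dioxan-3-yl]propanoate
Product: 13 methyl (2R)-2-[(3S,6S)-6-(2-iodoethyl)-6-methyl-1,2-dioxan-3-yl]propanoate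
Conditions: PPh3, I2, imidazole, CH2Cl2, 0 °C (premixed); then 12, 0 °C
Reagents that add atoms: iodine, II
Why: Appel-type iodination in which the alcohol attacks the preformed iodophosphonium salt and iodide displaces Ph3PO at the primary carbon, and premixing PPh3 with I2 leaves no free phosphine that could reduce the O–O bond.

Step 12
Reactants: 14 geranyl bromide
Product: 15 [(5E)-6,10-dimethylundeca-5,9-dien-1-yn-1-yl]trimethylsilane
Conditions: 1-(trimethylsilyl)propyne, n-BuLi, THF, −78 to −20 °C; then 14, −78 °C to rt
Reagents that add atoms: 1-(trimethylsilyl)propyne, CC#C[Si](C)(C)C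
Why: SN2 alkylation of the propargylic lithium reagent by the allylic bromide, the silyl group blocking the alkyne terminus and suppressing allene formation, with the E alkene of the geranyl unit unchanged.

Step 13
Reactants: 15 [(5E)-6,10-dimethylundeca-5,9-dien-1-yn-1-yl]trimethylsilane
Product: 16 (5E)-6,10-dimethylundeca-5,9-dien-1-yne
Conditions: K2CO3, MeOH, rt
Reagents that add atoms: none
Why: Base-catalysed protodesilylation of the alkynylsilane by methanol, which does not affect the two alkenes.

Step 14
Reactants: 16 (5E)-6,10-dimethylundeca-5,9-dien-1-yne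
Product: 18 (1E,5E)-1-iodo-2,6,10-trimethylundeca-1,5,9-triene, via alkenyldimethylalane 17 (not isolated)
Conditions: AlMe3, Cp2ZrCl2 (cat.), CH2Cl2, 0 °C to rt; then I2, THF, −30 to 0 °C
Reagents that add atoms: trimethylaluminium, C[Al](C)C; iodine, II
Why: Negishi zirconium-catalysed carboalumination adds methyl and aluminium syn across the terminal alkyne with aluminium at the terminus, and iodinolysis of the C–Al bond with retention gives the E iodide that stores the C9=C10 geometry.

Step 15
Reactants: 13 methyl (2R)-2-[(3S,6S)-6-(2-iodoethyl)-6-methyl-1,2-dioxan-3-yl]propanoate; 18 (1E,5E)-1-iodo-2,6,10-trimethylundeca-1,5,9-triene (1.5 equiv)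
Product: 19 methyl (2R)-2-{(3S,6R)-6-methyl-6-[(3E,7E)-4,8,12-trimethyltrideca-3,7,11-trien-1-yl]-1,2-dioxan-3-yl}propanoate
Conditions: NiBr2(dme) (10 mol %), 4,4'-di-tert-butyl-2,2'-bipyridine (dtbbpy, 10 mol %), NaI, DMA, undivided cell, RVC cathode, Zn anode, low constant current (about 2.2 F/mol) with the cathode held at the nickel wave, slow addition of 13, rt, Ar, no iron or steel parts
Reagents that add atoms: none
Why: Proposed new method: cathodic reduction of (dtbbpy)NiBr2 gives zerovalent nickel, which inserts with retention into the C–I bond of 18, monovalent nickel abstracts iodine from 13, the primary C8 radical is caught by the divalent alkenylnickel species, and reductive elimination from trivalent nickel forms C8–C9 while the zinc anode supplies the electrons. The closest known reaction types are the nickel-catalysed electroreductive cross-electrophile coupling of unactivated primary alkyl halides with C(sp2) halides and the nickel-electrocatalytic decarboxylative alkenylation of redox-active esters used to assemble 1,5-polyenes, and what is new is a dialkyl peroxide in the alkyl partner. No ring is closed and no stereocentre is created: C2, C3 and C6 are spectators because the radical sits at C8, and the E geometry of C9=C10 is inherited from 18 since oxidative addition and reductive elimination at an alkenyl carbon are stereoretentive. The selectivity needed is reduction of two C–I bonds in preference to the O–O bond; dissociative electron transfer to a dialkyl peroxide has a large intrinsic barrier and sets in far beyond the potential of the nickel bipyridine couple, so a current-limited electrolysis held at the nickel wave, unlike an excess of metal powder, should never offer the peroxide enough driving force. Inner-sphere attack of low-valent nickel on the O–O bond is disfavoured by its tertiary C6 and branched secondary C3 flanks, dialkyl peroxides oxidise nickel catalysts only on strong heating, and both iodides should react far faster. The C8 radical is γ to the ring oxygen on C6, so its only intramolecular path to the peroxide is a slow oxetane-forming homolytic substitution, whereas a radical at C7 would collapse to an epoxide, which is why the cut lies at C8–C9, and cross-selectivity comes from the different activation modes of the sp2 and sp3 iodides supported by the excess of 18.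

**Compound list**

1 | (R)-(−)-linalool | CC(C)=CCC[C@](C)(C=C)O | starting material
2 | (3R)-3,7-dimethyloct-6-ene-1,3-diol | CC(C)=CCC[C@](C)(CCO)O | intermediate
3 | (3R)-3-hydroxy-3,7-dimethyloct-6-en-1-yl 4-methylbenzenesulfonate | CC(C)=CCC[C@](C)(CCOS(=O)(=O)c1ccc(C)cc1)O | intermediate
4 | (2R)-2-methyl-2-(4-methylpent-3-en-1-yl)oxetane | CC(C)=CCC[C@]1(C)CCO1 | intermediate
5 | 3-[(2R)-2-methyloxetan-2-yl]propanal | O=CCC[C@]1(C)CCO1 | intermediate
6 | (3S,4R)-3-methyl-6-[(2R)-2-methyloxetan-2-yl]hex-1-en-4-ol | C=C[C@H](C)[C@H](O)CC[C@]1(C)CCO1 | intermediate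
7 | (3S,4R)-3-methyl-6-[(2R)-2-methyloxetan-2-yl]hex-1-en-4-yl methanesulfonate | C=C[C@H](C)[C@H](OS(C)(=O)=O)CC[C@]1(C)CCO1 | intermediate
8 | (3S,4R,7S)-7-hydroperoxy-9-hydroxy-3,7-dimethylnon-1-en-4-yl methanesulfonate | C=C[C@H](C)[C@H](OS(C)(=O)=O)CC[C@@](C)(CCO)OO | intermediate
9 | 2-{(3S,6S)-6-[(2S)-but-3-en-2-yl]-3-methyl-1,2-dioxan-3-yl}ethan-1-ol | C=C[C@H](C)[C@@H]1CC[C@@](C)(CCO)OO1 | intermediate
10 | (2R)-2-[(3S,6S)-6-(2-hydroxyethyl)-6-methyl-1,2-dioxan-3-yl]propanal (not isolated) | O=C[C@H](C)[C@@H]1CC[C@@](C)(CCO)OO1 | intermediate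
11 | (2R)-2-[(3S,6S)-6-(2-hydroxyethyl)-6-methyl-1,2-dioxan-3-yl]propanoic acid | OC(=O)[C@H](C)[C@@H]1CC[C@@](C)(CCO)OO1 | intermediate
12 | methyl (2R)-2-[(3S,6S)-6-(2-hydroxyethyl)-6-methyl-1,2-dioxan-3-yl]propanoate | COC(=O)[C@H](C)[C@@H]1CC[C@@](C)(CCO)OO1 | intermediate
13 | methyl (2R)-2-[(3S,6S)-6-(2-iodoethyl)-6-methyl-1,2-dioxan-3-yl]propanoate | COC(=O)[C@H](C)[C@@H]1CC[C@@](C)(CCI)OO1 | intermediate
14 | geranyl bromide, (2E)-1-bromo-3,7-dimethylocta-2,6-diene | CC(C)=CCC/C(C)=C/CBr | starting material
15 | [(5E)-6,10-dimethylundeca-5,9-dien-1-yn-1-yl]trimethylsilane | CC(C)=CCC/C(C)=C/CCC#C[Si](C)(C)C | intermediate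
16 | (5E)-6,10-dimethylundeca-5,9-dien-1-yne | CC(C)=CCC/C(C)=C/CCC#C | intermediate
17 | dimethyl[(1E,5E)-2,6,10-trimethylundeca-1,5,9-trien-1-yl]alane (not isolated) | CC(C)=CCC/C(C)=C/CC/C(C)=C/[Al](C)C | intermediate
18 | (1E,5E)-1-iodo-2,6,10-trimethylundeca-1,5,9-triene | CC(C)=CCC/C(C)=C/CC/C(C)=C/I | intermediate
19 | methyl (2R)-2-{(3S,6R)-6-methyl-6-[(3E,7E)-4,8,12-trimethyltrideca-3,7,11-trien-1-yl]-1,2-dioxan-3-yl}propanoate | COC(=O)[C@H](C)[C@@H]1CC[C@@](C)(CC/C=C(\C)CC/C=C(\C)CCC=C(C)C)OO1 | target

**Step count and risks**

Total step count: 15. Longest linear sequence: 12 (steps 1–11 and 15).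

Steps most likely to fail:

1. **Step 15** (bears the label "Proposed new method:").
   - Risk: reductive opening of the O–O bond by low-valent nickel or at the cathode, and homocoupling of either iodide, may outrun the cross-coupling.
   - Fallback with known chemistry, setting out from 18 and 13 and coming back at 19: the radical, reductive manifold is replaced by a redox-neutral, two-electron Negishi coupling of an unactivated primary alkyl iodide. Iodine–lithium exchange on 18 (t-BuLi, Et2O, −78 °C) and transmetalation with ZnBr2 should give bromo[(1E,5E)-2,6,10-trimethylundeca-1,5,9-trien-1-yl]zinc F1.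
   - F1 is then coupled with 13 under Pd2(dba)3, P(c-C5H9)3 and N-methylimidazole in THF/NMP. Zerovalent palladium attacks the C–I bond in an SN2 manner, no free radical or reducing metal meets the peroxide, and palladium–phosphine couplings are known to tolerate 1,2-dioxanes.

2. **Step 7.**
   - Risk: ionisation to a free tertiary cation may erode the configuration at C6, and hydrolysis to the 1,3-diol or elimination may compete with capture by H2O2.
   - Fallback, setting out from 7 and coming back at 9: the order of the two C–O bond formations is reversed so that the tertiary centre is attacked intramolecularly.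
   - Displacement of the mesylate of 7 with 2-methoxypropan-2-yl hydroperoxide (CsOH, DMF, inversion at C3) should give (2R)-2-{(3S,4S)-3-[(2-methoxypropan-2-yl)peroxy]-4-methylhex-5-en-1-yl}-2-methyloxetane F2.
   - Mild aqueous acetic acid releases (2R)-2-[(3S,4S)-3-hydroperoxy-4-methylhex-5-en-1-yl]-2-methyloxetane F3. Catalytic TMSOTf then lets the tethered hydroperoxide open the oxetane at C6 from the back (6-exo, inversion) to give 9 directly.

3. **Step 8.**
   - Risk: elimination of the hindered, β-branched mesylate to a diene, or base-induced Kornblum–DeLaMare fragmentation of the newly formed ring, may compete with ring closure.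
   - Fallback, setting out from 5 and coming back at 12: the substitution at C3 is replaced by a conjugate addition.
   - Wittig olefination of 5 with Ph3P=C(CH3)CO2CH3 should give methyl (2E)-2-methyl-5-[(2R)-2-methyloxetan-2-yl]pent-2-enoate F4. Perhydrolysis as in step 7 then gives methyl (2E,6S)-6-hydroperoxy-8-hydroxy-2,6-dimethyloct-2-enoate F5.
   - Amine-catalysed intramolecular oxa-Michael addition (Et2NH, CF3CH2OH) closes the dioxane. C6 is still fixed by the oxetane opening. C2 and C3 are then secured by chromatographic separation of diastereomers rather than by design, and the desired isomer is 12.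

**Further compounds**

F1 | step 15 | bromo[(1E,5E)-2,6,10-trimethylundeca-1,5,9-trien-1-yl]zinc | CC(C)=CCC/C(C)=C/CC/C(C)=C/[Zn]Br
F2 | step 7 | (2R)-2-{(3S,4S)-3-[(2-methoxypropan-2-yl)peroxy]-4-methylhex-5-en-1-yl}-2-methyloxetane | C=C[C@H](C)[C@@H](OOC(C)(C)OC)CC[C@]1(C)CCO1
F3 | step 7 | (2R)-2-[(3S,4S)-3-hydroperoxy-4-methylhex-5-en-1-yl]-2-methyloxetane | C=C[C@H](C)[C@@H](OO)CC[C@]1(C)CCO1
F4 | step 8 | methyl (2E)-2-methyl-5-[(2R)-2-methyloxetan-2-yl]pent-2-enoate | COC(=O)/C(C)=C/CC[C@]1(C)CCO1
F5 | step 8 | methyl (2E,6S)-6-hydroperoxy-8-hydroxy-2,6-dimethyloct-2-enoate | COC(=O)/C(C)=C/CC[C@@](C)(CCO)OO
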